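**Retrosynthetic overview**

- Feature used: with the lactone numbered O1, C2(=O), C3, C4, C5 and exocyclic C6, ring A is a 4-hydroxyphenyl group on the β-carbon C4, its OH para to the C4–aryl bond. An electron-poor alkyne and a 1-methoxy-3-silyloxybutadiene deliver exactly this 1,4-pattern, so ring A is grown on the lactone instead of being bought.
- Disconnection A (last step): ring A → C4-ethynyl (Z)-ylidenebutenolide + trans-1-methoxy-3-(trimethylsilyloxy)buta-1,3-diene ([4+2], then loss of MeOH and the silyl group).
- Disconnection B: C4–C(sp) bond → Sonogashira coupling of the C4 bromide with ethynyltrimethylsilane, then desilylation.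
- Disconnection C: C5=C6 → vinylogous aldol condensation of 4-bromofuran-2(5H)-one with 3-bromo-4-methoxybenzaldehyde, which brings in ring B and sets the (Z)-alkene.
- Ring order: the lactone and ring B are purchased; ring A is the only ring formed, in the last step.

Key step: step 4

Remark: the target is taken as the (Z)-isomer written in the SMILES (aryl group of ring B syn to the ring oxygen), and the two bromo building blocks, ethynyltrimethylsilane and the silyloxydiene are taken to be commercial.

**Route**

Step 1
Reactants: 1 4-bromofuran-2(5H)-one; 2 3-bromo-4-methoxybenzaldehyde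
Product: 5 (Z)-4-bromo-5-(3-bromo-4-methoxybenzylidene)furan-2(5H)-one, via silyloxyfuran 3 (not isolated), via silyl aldol adduct 4 (not isolated)
Conditions: t-BuMe2SiOTf, i-Pr2NEt, CH2Cl2, 0 °C to rt; then DBU, rt
Reagents that add atoms: tert-butyldimethylsilyl trifluoromethanesulfonate, CC(C)(C)[Si](C)(C)OS(=O)(=O)C(F)(F)F (its silyl group is held in 3 and 4 only and is lost again on the way to 5)
Why: Vinylogous Mukaiyama aldol addition of the silyloxyfuran formed in the flask to the activated aldehyde at C5, followed by DBU-induced E1cB loss of silanol, is the established one-pot aldol condensation route to 5-arylidene-4-halobutenolides, and the (Z)-alkene should result because it is the thermodynamically preferred isomer, with the aryl group syn to the ring oxygen and away from the C4 substituent.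

Step 2
Reactants: 5 (Z)-4-bromo-5-(3-bromo-4-methoxybenzylidene)furan-2(5H)-one; 6 ethynyltrimethylsilane
Product: 7 (Z)-5-(3-bromo-4-methoxybenzylidene)-4-((trimethylsilyl)ethynyl)furan-2(5H)-one
Conditions: PdCl2(PPh3)2 (cat.), CuI (cat.), i-Pr2NEt, THF (degassed), rt
Reagents that add atoms: none
Why: Sonogashira coupling, in which oxidative addition of zerovalent palladium to the C4–Br bond of the β-bromobutenolide (a vinylogous acyl bromide) should be much faster at room temperature than to the electron-rich aryl bromide ortho to the methoxy group, so that only the lactone bromide is replaced.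

Step 3
Reactants: 7 (Z)-5-(3-bromo-4-methoxybenzylidene)-4-((trimethylsilyl)ethynyl)furan-2(5H)-one
Product: 8 (Z)-5-(3-bromo-4-methoxybenzylidene)-4-ethynylfuran-2(5H)-one
Conditions: Bu4NF, AcOH, THF, −20 to 0 °C; the product is used directly in step 4
Reagents that add atoms: none
Why: Fluoride-mediated protodesilylation of an alkynylsilane, buffered with acetic acid so that no basic species can add to the enyne lactone or open the enol ester, which should leave the (Z)-alkene and the aryl bromide untouched.

Step 4
Reactants: 8 (Z)-5-(3-bromo-4-methoxybenzylidene)-4-ethynylfuran-2(5H)-one; 9 trans-1-methoxy-3-(trimethylsilyloxy)buta-1,3-diene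
Product: 11 target, via cyclohexadiene cycloadduct 10 (not isolated)
Conditions: 9 (3 equiv), toluene, 100 °C, sealed tube; then 1 M aq. HCl, THF, rt
Reagents that add atoms: none
Why: Proposed new method: a thermal normal-electron-demand [4+2] cycloaddition is proposed in which the electron-rich diene 9 adds across the C4 ethynyl group of 8, a vinylogous ynoate whose terminal alkyne carbon is the electrophilic δ-position of the C2(=O)–C3=C4–C≡C dienoate, so that the CH2 terminus of 9 should bond to the terminal alkyne carbon and the methoxy-bearing terminus to the internal one in one concerted, asynchronous event; the closest known reaction type is the Diels–Alder reaction of 1-methoxy-3-silyloxybutadienes with alkynoates and ynones, which after acid treatment gives para-hydroxyaryl esters and ketones. Ring A is closed by this intermolecular cycloaddition, which forms both new C–C bonds, and the 1,4-cyclohexadiene 10 should then be aromatized by the acid, which removes methanol and cleaves the O–Si bond to leave the free phenol para to C4. No stereocenter remains in the product: the CH(OMe) carbon of 10 forms as a racemate and is erased on aromatization, and the (Z)-C5=C6 alkene set in step 1 takes no part. The step needs regioselectivity (hydroxyl para and not meta to C4), which the matched polarization of diene and alkyne should secure, and chemoselectivity for the alkyne over the two lactone alkenes, which rests on C3=C4 being trisubstituted (attack there would create a quaternary C4) and on C5=C6 being an electron-rich enol ester alkene.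

**Compound list**

1 | 4-bromofuran-2(5H)-one | BrC1=CC(=O)OC1 | starting material
2 | 3-bromo-4-methoxybenzaldehyde | COc1ccc(C=O)cc1Br | starting material
3 | 4-bromo-2-(tert-butyldimethylsilyloxy)furan | CC(C)(C)[Si](C)(C)Oc1cc(Br)co1 | intermediate (not isolated)
4 | 4-bromo-5-[(3-bromo-4-methoxyphenyl)(tert-butyldimethylsilyloxy)methyl]furan-2(5H)-one (racemic mixture of diastereomers) | COc1ccc(C(O[Si](C)(C)C(C)(C)C)C2OC(=O)C=C2Br)cc1Br | intermediate (not isolated)
5 | (Z)-4-bromo-5-(3-bromo-4-methoxybenzylidene)furan-2(5H)-one | COc1ccc(/C=C2\OC(=O)C=C2Br)cc1Br | intermediate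
6 | ethynyltrimethylsilane | C#C[Si](C)(C)C | starting material
7 | (Z)-5-(3-bromo-4-methoxybenzylidene)-4-((trimethylsilyl)ethynyl)furan-2(5H)-one | COc1ccc(/C=C2\OC(=O)C=C2C#C[Si](C)(C)C)cc1Br | intermediate
8 | (Z)-5-(3-bromo-4-methoxybenzylidene)-4-ethynylfuran-2(5H)-one | COc1ccc(/C=C2\OC(=O)C=C2C#C)cc1Br | intermediate
9 | trans-1-methoxy-3-(trimethylsilyloxy)buta-1,3-diene | CO/C=C/C(=C)O[Si](C)(C)C | starting material
10 | (Z)-5-(3-bromo-4-methoxybenzylidene)-4-[6-methoxy-4-(trimethylsilyloxy)cyclohexa-1,4-dien-1-yl]furan-2(5H)-one (racemic at the CH(OMe) carbon) | COc1ccc(/C=C2\OC(=O)C=C2C2=CCC(O[Si](C)(C)C)=CC2OC)cc1Br | intermediate (not isolated)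
11 | (Z)-5-(3-bromo-4-methoxybenzylidene)-4-(4-hydroxyphenyl)furan-2(5H)-one | COc1ccc(/C=C2\OC(=O)C=C2c2ccc(O)cc2)cc1Br | target

**Step count**

Total steps: 4. Longest linear sequence: 4 steps (1 → 5 → 7 → 8 → 11).

**Steps most likely to fail, with fallbacks**

1. Step 4 (proposed new method). The alkyne of 8 is activated only through the C3=C4 bond and may be too weak a dienophile. In that case thermal oligomerization of the terminal enyne, cycloaddition at C3=C4, or decomposition of the diene could outrun the wanted cycloaddition. The fallback sets out from 5 and returns to the route at 11, and it attaches ring A as a preformed aryl group instead of building it. Suzuki–Miyaura coupling of 5 with 4-(tert-butyldimethylsilyloxy)phenylboronic acid (Pd(PPh3)4, K3PO4, toluene–water, 45 °C) is a known way to arylate C4 of 4-bromo-5-arylidenebutenolides and should react at the activated lactone bromide first. It should give (Z)-5-(3-bromo-4-methoxybenzylidene)-4-[4-(tert-butyldimethylsilyloxy)phenyl]furan-2(5H)-one F1. Cleavage of the aryl silyl ether (Bu4NF, AcOH, THF, 0 °C) should then give 11; any silyl ether already lost during the coupling is simply 11.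

2. Step 2. Site selectivity between the two C–Br bonds may be incomplete, so that some coupling also occurs at the aryl bromide, or the amine may degrade the bromobutenolide before coupling. The fallback sets out from 1 and returns to the route at 7, and it inverts the order of the two C–C bond formations so that no aryl bromide is present during the palladium step. Sonogashira coupling of 1 with 6 (PdCl2(PPh3)2, CuI, i-Pr2NEt, THF, rt) should give 4-((trimethylsilyl)ethynyl)furan-2(5H)-one F2. The one-pot vinylogous aldol condensation of F2 with 2 (t-BuMe2SiOTf, i-Pr2NEt, CH2Cl2, then DBU) should then pass through 2-(tert-butyldimethylsilyloxy)-4-((trimethylsilyl)ethynyl)furan F3 and the silylated aldol adduct 5-[(3-bromo-4-methoxyphenyl)(tert-butyldimethylsilyloxy)methyl]-4-((trimethylsilyl)ethynyl)furan-2(5H)-one F4, neither isolated, to 7.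

3. Step 3. Fluoride or adventitious base may add in conjugate fashion to the enyne or open the lactone during desilylation, and the freed terminal enyne may oligomerize on concentration. The fallback sets out from 5 and returns to the route at 8, and it avoids the silyl group altogether. Stille coupling of 5 with tributyl(ethynyl)stannane (Pd(PPh3)4, toluene, 50 °C) should install the free ethynyl group directly under neutral conditions, again at the activated lactone bromide. No new compound lies on this path (F0). The toluene solution of 8 could be filtered through silica and carried into step 4 without concentration.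

**Further compounds**

F1 | step 4 | (Z)-5-(3-bromo-4-methoxybenzylidene)-4-[4-(tert-butyldimethylsilyloxy)phenyl]furan-2(5H)-one | COc1ccc(/C=C2\OC(=O)C=C2c2ccc(O[Si](C)(C)C(C)(C)C)cc2)cc1Br
F2 | step 2 | 4-((trimethylsilyl)ethynyl)furan-2(5H)-one | C[Si](C)(C)C#CC1=CC(=O)OC1
F3 | step 2 | 2-(tert-butyldimethylsilyloxy)-4-((trimethylsilyl)ethynyl)furan | CC(C)(C)[Si](C)(C)Oc1cc(C#C[Si](C)(C)C)co1
F4 | step 2 | 5-[(3-bromo-4-methoxyphenyl)(tert-butyldimethylsilyloxy)methyl]-4-((trimethylsilyl)ethynyl)furan-2(5H)-one | COc1ccc(C(O[Si](C)(C)C(C)(C)C)C2OC(=O)C=C2C#C[Si](C)(C)C)cc1Br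
F0 | step 3 | none | none
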